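**Retrosynthetic overview**
- Target ⇐ aromatic Claisen rearrangement of the (2S)-5-O-(1,1-dimethylallyl)flavanone; the ether oxygen passes its C5 unit to C6, the only free ortho position.
- C ring (the only ring made, O1–C2 bond) ⇐ catalytic enantioselective chalcone-isomerase-type 6-endo oxa-Michael closure of a 2′-hydroxy-6′-(1,1-dimethylallyloxy)chalcone. The ether leaves one phenol free, so there is one closure mode and no fast racemic background.
- Chalcone ⇐ Claisen–Schmidt condensation of mono-etherified 2′,6′-dihydroxy-4′-methoxyacetophenone with 2-geranyl-3,4-dimethoxybenzaldehyde.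
- Aldehyde ⇐ veratraldehyde by α-amino-alkoxide-directed C2 lithiation and geranylation; ether ⇐ Pd-catalysed O-alkylation with a tertiary allylic carbonate.
- Ring order: A and B rings are bought; the pyranone C ring is closed after both terpenoid units are on board.

Assumption: the quinidine-derived thiourea is taken to give the 2S closure in step 5. The sense is checked on the first run (chiral HPLC, CD); if it is 2R, the commercial quinine-derived pseudoenantiomer is used in the same step.

**Step 1**
Reactants: 1 3,4-dimethoxybenzaldehyde (veratraldehyde); 2 geranyl bromide [(2E)-1-bromo-3,7-dimethylocta-2,6-diene]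
Product: 6 2-[(2E)-3,7-dimethylocta-2,6-dien-1-yl]-3,4-dimethoxybenzaldehyde, via lithium α-amino alkoxide 3 (not isolated), via C2-aryllithium 4 (not isolated), via geranylated α-amino alkoxide 5 (not isolated)
Conditions: Me2N(CH2)2N(Me)Li (1.1 equiv, from the amine + n-BuLi), THF, −20 °C; n-BuLi (3 equiv), −20 °C, 24 h; CuBr·SMe2 (20 mol%), 2 (3.5 equiv), −78 → 0 °C; H2O
Reagents that add atoms: lithium N,N,N′-trimethylethylenediamide, CN([Li])CCN(C)C (its atoms are in 3, 4 and 5 only and leave on work-up); n-butyllithium, [Li]CCCC (gives the lithium of 4); nothing from either stays in 6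
Why: Comins-type directed ortho-metalation, in which the in-situ α-amino alkoxide protects the aldehyde and, together with the 3-OMe group, directs lithiation to C2; copper-catalysed SN2 coupling with the primary allylic bromide then keeps the E olefin, and no stereocentre is formed.

**Step 2**
Reactants: 7 2-methylbut-3-en-2-ol
Product: 9 tert-butyl 2-methylbut-3-en-2-yl carbonate, via lithium alkoxide 8 (not isolated)
Conditions: n-BuLi (1.0 equiv), THF, 0 °C; Boc2O (1.05 equiv), 0 °C → rt; H2O; distillation
Reagents that add atoms: di-tert-butyl dicarbonate (Boc2O), CC(C)(C)OC(=O)OC(=O)OC(C)(C)C; n-butyllithium, [Li]CCCC (gives the lithium of 8 only)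
Why: O-acylation of the tertiary lithium alkoxide by Boc2O (mixed carbonate formation) is clean because the alkoxide is formed quantitatively first.

**Step 3**
Reactants: 10 1-(2,6-dihydroxy-4-methoxyphenyl)ethan-1-one; 9 tert-butyl 2-methylbut-3-en-2-yl carbonate
Product: 11 1-[2-hydroxy-4-methoxy-6-(2-methylbut-3-en-2-yloxy)phenyl]ethan-1-one
Conditions: 9 (1.1 equiv), Pd(PPh3)4 (3 mol%), THF, 0 °C → rt, stopped as soon as 9 is consumed; work-up and chromatography below 25 °C
Reagents that add atoms: none
Why: Tsuji–Trost decarboxylative O-allylation, in which the phenoxide attacks the more substituted terminus of the 1,1-dimethyl-π-allyl palladium under kinetic control to give the tertiary ether; the two OH groups of 10 are equivalent and the remaining one is chelated to the ketone, so mono-etherification is favoured.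

**Step 4**
Reactants: 11 1-[2-hydroxy-4-methoxy-6-(2-methylbut-3-en-2-yloxy)phenyl]ethan-1-one; 6 2-[(2E)-3,7-dimethylocta-2,6-dien-1-yl]-3,4-dimethoxybenzaldehyde
Product: 13 (2E)-3-{2-[(2E)-3,7-dimethylocta-2,6-dien-1-yl]-3,4-dimethoxyphenyl}-1-[2-hydroxy-4-methoxy-6-(2-methylbut-3-en-2-yloxy)phenyl]prop-2-en-1-one, via aldol adduct 12 (not isolated)
Conditions: KOH (50% aq, 10 equiv), EtOH, 0 °C → rt, 36 h, N2; AcOH to pH 6 at 0 °C
Reagents that add atoms: none
Why: Claisen–Schmidt condensation (aldol addition, then E1cB dehydration to the E enone); in strong base the chalcone sits as its phenoxide and does not cyclise, the tertiary allyl ether is base-stable, and the weak-acid quench spares it.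

**Step 5**
Reactants: 13 the 2′-hydroxy-6′-(1,1-dimethylallyloxy)chalcone
Product: 14 (2S)-2-{2-[(2E)-3,7-dimethylocta-2,6-dien-1-yl]-3,4-dimethoxyphenyl}-7-methoxy-5-(2-methylbut-3-en-2-yloxy)-2,3-dihydro-4H-chromen-4-one
Conditions: quinidine-derived epi-9-amino thiourea [N-(3,5-bis(trifluoromethyl)phenyl)-N′-((9R)-6′-methoxycinchonan-9-yl)thiourea] (10 mol%), toluene (0.1 M), −20 → 0 °C, 48–72 h; silica plug to remove the catalyst before any warming
Reagents that add atoms: none
Why: Proposed new method: a chalcone-isomerase-like 6-endo-trig oxa-Michael addition in which the quinuclidine nitrogen deprotonates the 2′-OH while the thiourea hydrogen-bonds the enone carbonyl, so the phenoxide is delivered to one face of C-β and C2 is set as S under catalyst control; the closest known reaction types are the cinchona–thiourea-catalysed cyclisation of 2′-hydroxyaryl alkylidene β-ketoesters to 3-carboxyflavanones and the amine-catalysed, modest-ee cyclisation of 6′-substituted 2′-hydroxychalcones, and here the 6′-tert-alkoxy group twists the aryl ketone to speed closure and blocks the second phenol.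

**Step 6**
Reactants: 14 the (2S)-5-O-(1,1-dimethylallyl)flavanone
Product: 16 (2S)-2-{2-[(2E)-3,7-dimethylocta-2,6-dien-1-yl]-3,4-dimethoxyphenyl}-5-hydroxy-7-methoxy-6-(3-methylbut-2-en-1-yl)-2,3-dihydro-4H-chromen-4-one, via ortho-dienone 15 (not isolated)
Conditions: degassed toluene (0.05 M), 120 °C, sealed tube, 4–6 h
Reagents that add atoms: none
Why: aromatic Claisen rearrangement ([3,3]-sigmatropic shift) of the aryl 1,1-dimethylallyl ether to C6, the only open ortho position since C4a is blocked, followed by enolisation to the chelated 5-OH phenol; the conditions are neutral and no bond at C2 is touched, so the S configuration is kept.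

**Compound list**
1 | 3,4-dimethoxybenzaldehyde (veratraldehyde) | COc1ccc(C=O)cc1OC | starting material
2 | geranyl bromide, (2E)-1-bromo-3,7-dimethylocta-2,6-diene | BrC/C=C(\C)CCC=C(C)C | starting material
3 | lithium α-amino alkoxide from 1 and lithium N,N,N′-trimethylethylenediamide | COc1ccc(C(O[Li])N(C)CCN(C)C)cc1OC | intermediate
4 | C2-lithiated α-amino alkoxide (aryllithium between the masked CHO and 3-OMe) | COc1ccc(C(O[Li])N(C)CCN(C)C)c([Li])c1OC | intermediate
5 | lithium α-amino alkoxide of the 2-geranyl aldehyde | COc1ccc(C(O[Li])N(C)CCN(C)C)c(C/C=C(\C)CCC=C(C)C)c1OC | intermediate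
6 | 2-[(2E)-3,7-dimethylocta-2,6-dien-1-yl]-3,4-dimethoxybenzaldehyde | COc1ccc(C=O)c(C/C=C(\C)CCC=C(C)C)c1OC | intermediate
7 | 2-methylbut-3-en-2-ol | CC(C)(O)C=C | starting material
8 | lithium 2-methylbut-3-en-2-olate | CC(C)(O[Li])C=C | intermediate
9 | tert-butyl 2-methylbut-3-en-2-yl carbonate | CC(C)(C)OC(=O)OC(C)(C)C=C | intermediate
10 | 1-(2,6-dihydroxy-4-methoxyphenyl)ethan-1-one | CC(=O)c1c(O)cc(OC)cc1O | starting material
11 | 1-[2-hydroxy-4-methoxy-6-(2-methylbut-3-en-2-yloxy)phenyl]ethan-1-one | CC(=O)c1c(O)cc(OC)cc1OC(C)(C)C=C | intermediate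
12 | aldol adduct (racemic β-hydroxy ketone) of 11 and 6 | COc1cc(O)c(C(=O)CC(O)c2ccc(OC)c(OC)c2C/C=C(\C)CCC=C(C)C)c(OC(C)(C)C=C)c1 | intermediate
13 | (2E)-3-{2-[(2E)-3,7-dimethylocta-2,6-dien-1-yl]-3,4-dimethoxyphenyl}-1-[2-hydroxy-4-methoxy-6-(2-methylbut-3-en-2-yloxy)phenyl]prop-2-en-1-one | COc1cc(O)c(C(=O)/C=C/c2ccc(OC)c(OC)c2C/C=C(\C)CCC=C(C)C)c(OC(C)(C)C=C)c1 | intermediate
14 | (2S)-2-{2-[(2E)-3,7-dimethylocta-2,6-dien-1-yl]-3,4-dimethoxyphenyl}-7-methoxy-5-(2-methylbut-3-en-2-yloxy)-2,3-dihydro-4H-chromen-4-one | COc1cc2c(c(OC(C)(C)C=C)c1)C(=O)C[C@@H](c1ccc(OC)c(OC)c1C/C=C(\C)CCC=C(C)C)O2 | intermediate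
15 | ortho-dienone: (2S)-2-aryl-7-methoxy-6-(3-methylbut-2-en-1-yl)-2,3-dihydro-4H-chromene-4,5(6H)-dione, C6 epimers | COC1=CC2=C(C(=O)C1CC=C(C)C)C(=O)C[C@@H](c1ccc(OC)c(OC)c1C/C=C(\C)CCC=C(C)C)O2 | intermediate
16 | (2S)-2-{2-[(2E)-3,7-dimethylocta-2,6-dien-1-yl]-3,4-dimethoxyphenyl}-5-hydroxy-7-methoxy-6-(3-methylbut-2-en-1-yl)-2,3-dihydro-4H-chromen-4-one (CNP0112088.1) | COc1cc2c(c(O)c1CC=C(C)C)C(=O)C[C@@H](c1ccc(OC)c(OC)c1C/C=C(\C)CCC=C(C)C)O2 | target

**Totals**
Total step count: 6.
Longest linear sequence: 5 steps (7 → 9 → 11 → 13 → 14 → 16; four steps from acetophenone 10).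

**Three steps most likely to fail**

Step 5 (enantioselective closure; risk of low ee, slow turnover, or erosion by reversible opening). The fallback sets out from 13 and comes back at 14. Chalcone 13 is closed without a chiral catalyst (DBU 20 mol%, MeCN, rt) to racemic 2-{2-[(2E)-3,7-dimethylocta-2,6-dien-1-yl]-3,4-dimethoxyphenyl}-7-methoxy-5-(2-methylbut-3-en-2-yloxy)chroman-4-one F5. This is resolved by preparative chiral SFC on an amylose tris(3,5-dimethylphenylcarbamate) phase, and the 2S enantiomer is 14. The 2R enantiomer is returned to the racemate with DBU through the chalcone and recycled.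

Step 3 (Pd-catalysed tertiary ether formation; risk of linear O-prenyl ether, C-allylation or bis-ether). The fallback sets out from 10 and comes back at 11. Acetophenone 10 is alkylated with 3-chloro-3-methylbut-1-yne (K2CO3, KI, CuI cat., acetone, 50 °C) to 1-[2-hydroxy-4-methoxy-6-(2-methylbut-3-yn-2-yloxy)phenyl]ethan-1-one F4. Lindlar semihydrogenation (H2 1 atm, Pd/CaCO3–Pb, quinoline, EtOAc, rt) of the alkyne then gives 11.

Step 1 (geranylation of the dianion beside excess n-BuLi; risk of SN2′ attack, Wurtz coupling or low conversion). The fallback sets out from 1, passes through the same in-flask species 3 and 4, and comes back at 6. Aryllithium 4 is quenched with I2 (THF, −78 °C) to the lithium α-amino alkoxide of 2-iodo-3,4-dimethoxybenzaldehyde F1. Aqueous work-up hydrolyses this to 2-iodo-3,4-dimethoxybenzaldehyde F2, which is purified. Separately, 2 and Bu3SnLi (THF, −78 °C) give tributyl[(2E)-3,7-dimethylocta-2,6-dien-1-yl]stannane F3. Stille coupling of the aryl iodide with the stannane (Pd2(dba)3, AsPh3, CuI, DMF, 60 °C) gives 6.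

**Further compounds**
F1 | step 1 | lithium α-amino alkoxide of 2-iodo-3,4-dimethoxybenzaldehyde (in flask) | COc1ccc(C(O[Li])N(C)CCN(C)C)c(I)c1OC
F2 | step 1 | 2-iodo-3,4-dimethoxybenzaldehyde | COc1ccc(C=O)c(I)c1OC
F3 | step 1 | tributyl[(2E)-3,7-dimethylocta-2,6-dien-1-yl]stannane | CCCC[Sn](CCCC)(CCCC)C/C=C(\C)CCC=C(C)C
F4 | step 3 | 1-[2-hydroxy-4-methoxy-6-(2-methylbut-3-yn-2-yloxy)phenyl]ethan-1-one | CC(=O)c1c(O)cc(OC)cc1OC(C)(C)C#C
F5 | step 5 | racemic 2-{2-[(2E)-3,7-dimethylocta-2,6-dien-1-yl]-3,4-dimethoxyphenyl}-7-methoxy-5-(2-methylbut-3-en-2-yloxy)chroman-4-one | COc1cc2c(c(OC(C)(C)C=C)c1)C(=O)CC(c1ccc(OC)c(OC)c1C/C=C(\C)CCC=C(C)C)O2
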